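## Retrosynthetic overview

1. The target comes from its primary acetate by ester methanolysis. The γ-lactone comes from a bicyclic mixed acetal (a furo[2,3-b]pyran) by acetal hydrolysis and lactol oxidation.
2. The lactone C4–OH and C5–isobutenyl groups come from the cyclic enol ether of that acetal: epoxidation anti to the acetal oxygen, then anti (SN2) opening with an isobutenyl Grignard reagent.
3. The bicyclic dienyl acetal comes from an (E)-enal and 3-vinylfuran by a catalytic asymmetric dearomative oxa-[4+2]. This forms the C2′–C3′ bond and the acetal C–O bond, sets C3′ and the ring-fusion centre, and locks the later exocyclic alkene as Z.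
4. The enal comes from geranyl acetate (allylic oxidation); 3-vinylfuran comes from furan-3-carbaldehyde (Wittig).
5. Ring order: the dihydropyran ring is closed onto the furan first; the former furan ring is then functionalised and becomes the γ-lactone when the pyran ring is opened.

Assumptions: locants are those of each compound's own name. Furo[2,3-b]pyran C2, C3, C3a, C7a become lactone C5, C4, C3, C2, and C4–C6 become side-chain C1′–C3′. The (1R,2S)-aminoindanol-derived chromium catalyst is taken to give the (6R,7aS) endo adduct; if its facial sense is the opposite, its enantiomer is used.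

## Route

Step 1
Reactants: 1 geranyl acetate
Product: 2 (2E,6E)-3,7-dimethyl-8-oxoocta-2,6-dien-1-yl acetate
Conditions: SeO2 (1.3 equiv), dioxane, 80 °C
Reagents that add atoms: selenium dioxide O=[Se]=O
Why: Riley allylic oxidation (ene reaction then [2,3]-shift) takes place at the (E)-methyl group of the more electron-rich, non-acetoxylated trisubstituted alkene and runs on to the (E)-enal with excess oxidant; no stereocenter is formed.

Step 2
Reactants: 3 furan-3-carbaldehyde
Product: 4 3-vinylfuran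
Conditions: Ph3PCH3Br (1.1 equiv), KOtBu (1.1 equiv), Et2O, 0 °C to rt; distil
Reagents that add atoms: methyltriphenylphosphonium bromide C[P+](c1ccccc1)(c1ccccc1)c1ccccc1.[Br-]
Why: Wittig methylenation of the aldehyde with the non-stabilised ylide gives the volatile vinylfuran; no stereocenter is formed.

Step 3
Reactants: 2 (2E,6E)-3,7-dimethyl-8-oxoocta-2,6-dien-1-yl acetate; 4 3-vinylfuran
Product: 5 (2E,6E)-7-[(6R,7aS)-5,6-dihydro-7aH-furo[2,3-b]pyran-6-yl]-3-methylocta-2,6-dien-1-yl acetate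
Conditions: CrCl(L) (5 mol%; L = dianion of the Schiff base of 3-(1-adamantyl)-2-hydroxy-5-methylbenzaldehyde with (1R,2S)-1-aminoindan-2-ol), 4 (2 equiv), 4 Å MS, neat, rt, 48 h; filter through Et3N-deactivated silica
Reagents that add atoms: none
Why: Proposed new method: 3-vinylfuran can react as a 1-alkoxy-1,3-diene through its vinyl group and the ring C2=C3 bond (the ring oxygen raises the HOMO and stabilises oxocarbenium character at C2), so the chiral Lewis-acidic chromium chloride complex (trivalent chromium) should promote an endo oxa-[4+2] at the aldehyde C=O (the trisubstituted enal C=C is too hindered to compete), breaking the furan aromaticity and giving the cis-2,6 acetal in which the catalyst sets C6 (R) and the endo approach sets C7a (S), while the new ring fixes the later exocyclic alkene as Z; the closest known reactions are chromium-catalysed asymmetric hetero-Diels–Alder reactions of 1-alkoxydienes with unactivated aldehydes and extra-annular Diels–Alder reactions of vinylfurans.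

Step 4
Reactants: 5 (2E,6E)-7-[(6R,7aS)-5,6-dihydro-7aH-furo[2,3-b]pyran-6-yl]-3-methylocta-2,6-dien-1-yl acetate
Product: 7 (2E,6E)-7-[(2R,3S,6R,7aR)-3-hydroxy-2-(2-methylprop-1-en-1-yl)-2,3,5,6-tetrahydro-7aH-furo[2,3-b]pyran-6-yl]-3-methylocta-2,6-dien-1-yl acetate, via epoxide 6 (not isolated)
Conditions: DMDO (1.05 equiv), acetone/CH2Cl2, −78 °C; evaporate at −20 °C; (CH3)2C=CHMgBr (1.3 equiv), THF, −78 °C; H2O
Reagents that add atoms: dimethyldioxirane CC1(C)OO1; (2-methylprop-1-en-1-yl)magnesium bromide CC(C)=C[Mg]Br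
Why: Dioxirane epoxidation of the electron-rich cyclic enol ether (glycal-type; the side-chain alkenes carry allylic oxygen and react more slowly) occurs anti to the pseudo-axial O7, and SN2 opening of the 1,2-anhydro acetal at the anomeric carbon by the alkenyl Grignard reagent (inversion, as in C-glycosylation of glycal epoxides) gives the 2,3-trans product, so C3 (S) and C2 (R) are relayed from C7a while the acetate survives at −78 °C.

Step 5
Reactants: 7 (2E,6E)-7-[(2R,3S,6R,7aR)-3-hydroxy-2-(2-methylprop-1-en-1-yl)-2,3,5,6-tetrahydro-7aH-furo[2,3-b]pyran-6-yl]-3-methylocta-2,6-dien-1-yl acetate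
Product: 9 (2E,6E,8R,10Z)-8-hydroxy-10-[(4S,5R)-4-hydroxy-5-(2-methylprop-1-en-1-yl)-2-oxooxolan-3-ylidene]-3,7-dimethyldeca-2,6-dien-1-yl acetate, via lactol 8 (not isolated)
Conditions: PPTS (0.1 equiv), THF/H2O (4:1), 0 °C; concentrate; Ag2CO3 on Celite (5 equiv), toluene, 80 °C
Reagents that add atoms: water O
Why: Mild acid hydrolysis of the allylic bicyclic acetal (exocyclic C7a–O7 cleavage to the five-membered oxocarbenium ion) gives the γ-lactol, and Fetizon oxidation converts the lactol into the γ-lactone faster than it touches the secondary alcohols or the alkenes; no stereocenter is created and the ring-derived Z-alkene is retained.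

Step 6
Reactants: 9 (2E,6E,8R,10Z)-8-hydroxy-10-[(4S,5R)-4-hydroxy-5-(2-methylprop-1-en-1-yl)-2-oxooxolan-3-ylidene]-3,7-dimethyldeca-2,6-dien-1-yl acetate
Product: 10 (3Z,4S,5R)-3-[(3R,4E,8E)-3,10-dihydroxy-4,8-dimethyldeca-4,8-dien-1-ylidene]-4-hydroxy-5-(2-methylprop-1-en-1-yl)oxolan-2-one
Conditions: K2CO3 (0.2 equiv), MeOH, 0 °C, 1 h; pH 7 buffer
Reagents that add atoms: none
Why: Zemplén-type transesterification removes the primary allylic acetate without affecting the stereocenters (C4 carries no α-hydrogen for elimination), and catalytic carbonate lets any δ-lactone isomer relactonise to the γ-lactone of the target.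

## Compound list

1 | geranyl acetate, (2E)-3,7-dimethylocta-2,6-dien-1-yl acetate | CC(C)=CCC/C(C)=C/COC(C)=O | starting material
2 | (2E,6E)-3,7-dimethyl-8-oxoocta-2,6-dien-1-yl acetate | O=C/C(C)=C/CC/C(C)=C/COC(C)=O | intermediate
3 | furan-3-carbaldehyde | O=Cc1ccoc1 | starting material
4 | 3-vinylfuran (3-ethenylfuran) | C=Cc1ccoc1 | intermediate
5 | (2E,6E)-7-[(6R,7aS)-5,6-dihydro-7aH-furo[2,3-b]pyran-6-yl]-3-methylocta-2,6-dien-1-yl acetate | [C@H]1(/C(C)=C/CC/C(C)=C/COC(C)=O)CC=C2C=CO[C@H]2O1 | intermediate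
6 | (2E,6E)-7-[(2R,3S,6R,7aR)-2,3-epoxy-2,3,5,6-tetrahydro-7aH-furo[2,3-b]pyran-6-yl]-3-methylocta-2,6-dien-1-yl acetate (oxirane oxygen anti to O7) | [C@H]1(/C(C)=C/CC/C(C)=C/COC(C)=O)CC=C2[C@@H]3O[C@@H]3O[C@H]2O1 | intermediate
7 | (2E,6E)-7-[(2R,3S,6R,7aR)-3-hydroxy-2-(2-methylprop-1-en-1-yl)-2,3,5,6-tetrahydro-7aH-furo[2,3-b]pyran-6-yl]-3-methylocta-2,6-dien-1-yl acetate | [C@H]1(/C(C)=C/CC/C(C)=C/COC(C)=O)CC=C2[C@H](O)[C@@H](C=C(C)C)O[C@H]2O1 | intermediate
8 | (2E,6E,8R,10Z)-10-[(4S,5R)-2,4-dihydroxy-5-(2-methylprop-1-en-1-yl)oxolan-3-ylidene]-8-hydroxy-3,7-dimethyldeca-2,6-dien-1-yl acetate (anomers) | CC(C)=C[C@H]1OC(O)/C(=C\C[C@@H](O)/C(C)=C/CC/C(C)=C/COC(C)=O)[C@@H]1O | intermediate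
9 | (2E,6E,8R,10Z)-8-hydroxy-10-[(4S,5R)-4-hydroxy-5-(2-methylprop-1-en-1-yl)-2-oxooxolan-3-ylidene]-3,7-dimethyldeca-2,6-dien-1-yl acetate | CC(C)=C[C@H]1OC(=O)/C(=C\C[C@@H](O)/C(C)=C/CC/C(C)=C/COC(C)=O)[C@@H]1O | intermediate
10 | (3Z,4S,5R)-3-[(3R,4E,8E)-3,10-dihydroxy-4,8-dimethyldeca-4,8-dien-1-ylidene]-4-hydroxy-5-(2-methylprop-1-en-1-yl)oxolan-2-one | CC(C)=C[C@H]1OC(=O)/C(=C\C[C@@H](O)/C(C)=C/CC/C(C)=C/CO)[C@@H]1O | target

## Step count and risks

Total steps: 6. Longest linear sequence: 5 steps (1 → 2 → 5 → 7 → 9 → 10; equally 3 → 4 → 5 → 7 → 9 → 10).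

Steps most likely to fail:

Step 3 (dearomative cycloaddition). The diene may be too unreactive, or the acetal may rearomatise to the ene-type product. Fallback, from 2 and 3 back to 5: make the C–C bond by carbonyl addition and dearomatise afterwards. Compound 3 is homologated (dimethyl (1-diazo-2-oxopropyl)phosphonate, K2CO3, MeOH) to 3-ethynylfuran F1. Hydroboration with Cy2BH, transfer to zinc with Me2Zn and addition to 2 in the presence of (+)-MIB (enantiomer chosen for R) give (2E,6E,8R,9E)-10-(furan-3-yl)-8-hydroxy-3,7-dimethyldeca-2,6,9-trien-1-yl acetate F2. PhSeCl/K2CO3 at −78 °C then induces a dearomative 6-endo selenoetherification in which the hydroxyl closes onto furan C2, giving (2E,6E)-3-methyl-7-[(6S,7aS)-5-(phenylselanyl)-5,6-dihydro-7aH-furo[2,3-b]pyran-6-yl]octa-2,6-dien-1-yl acetate F3. Bu3SnH/AIBN removes selenium and returns 5.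

Step 4 (facial selectivity of oxygen transfer). Fallback, from 5 back to 6: if DMDO delivers oxygen mainly syn to O7, the same facial preference is turned into the required epoxide through a halohydrin. NBS in wet THF at −78 °C gives the trans-bromohydrin (2E,6E)-7-[(2R,3R,6R,7aR)-3-bromo-2-hydroxy-2,3,5,6-tetrahydro-7aH-furo[2,3-b]pyran-6-yl]-3-methylocta-2,6-dien-1-yl acetate F4 (bromine syn to O7, anomeric hydroxyl trans to it). K2CO3 closes it with inversion at C3 to epoxide 6, which is opened by the Grignard reagent as in step 4.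

Step 5 (ring size of the lactol and lactone; the thermodynamic preference for the γ-lactone over the δ-lactone is assumed, not established). Fallback, from 7 back to 9: cleave the acetal by silyl transfer so that the C6 oxygen is capped before the lactol forms. TESOTf (3 equiv)/2,4,6-collidine silylates O3 and opens the exocyclic C7a–O7 bond (O7 leaves as its TES ether). Aqueous work-up gives (2E,6E,8R,10Z)-10-[(4S,5R)-2-hydroxy-5-(2-methylprop-1-en-1-yl)-4-(triethylsilyloxy)oxolan-3-ylidene]-3,7-dimethyl-8-(triethylsilyloxy)deca-2,6-dien-1-yl acetate F5. Ag2CO3 on Celite gives (2E,6E,8R,10Z)-3,7-dimethyl-10-[(4S,5R)-5-(2-methylprop-1-en-1-yl)-2-oxo-4-(triethylsilyloxy)oxolan-3-ylidene]-8-(triethylsilyloxy)deca-2,6-dien-1-yl acetate F6, which cannot isomerise to the δ-lactone. PPTS/MeOH removes both silyl ethers to give 9.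

Further compounds
F1 | step 3 | 3-ethynylfuran | C#Cc1ccoc1
F2 | step 3 | (2E,6E,8R,9E)-10-(furan-3-yl)-8-hydroxy-3,7-dimethyldeca-2,6,9-trien-1-yl acetate | c1occc1/C=C/[C@@H](O)/C(C)=C/CC/C(C)=C/COC(C)=O
F3 | step 3 | (2E,6E)-3-methyl-7-[(6S,7aS)-5-(phenylselanyl)-5,6-dihydro-7aH-furo[2,3-b]pyran-6-yl]octa-2,6-dien-1-yl acetate (C5 epimers) | [C@H]1(/C(C)=C/CC/C(C)=C/COC(C)=O)C([Se]c3ccccc3)C=C2C=CO[C@H]2O1
F4 | step 4 | (2E,6E)-7-[(2R,3R,6R,7aR)-3-bromo-2-hydroxy-2,3,5,6-tetrahydro-7aH-furo[2,3-b]pyran-6-yl]-3-methylocta-2,6-dien-1-yl acetate | [C@H]1(/C(C)=C/CC/C(C)=C/COC(C)=O)CC=C2[C@@H](Br)[C@H](O)O[C@H]2O1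
F5 | step 5 | (2E,6E,8R,10Z)-10-[(4S,5R)-2-hydroxy-5-(2-methylprop-1-en-1-yl)-4-(triethylsilyloxy)oxolan-3-ylidene]-3,7-dimethyl-8-(triethylsilyloxy)deca-2,6-dien-1-yl acetate | CC(C)=C[C@H]1OC(O)/C(=C\C[C@@H](O[Si](CC)(CC)CC)/C(C)=C/CC/C(C)=C/COC(C)=O)[C@@H]1O[Si](CC)(CC)CC
F6 | step 5 | (2E,6E,8R,10Z)-3,7-dimethyl-10-[(4S,5R)-5-(2-methylprop-1-en-1-yl)-2-oxo-4-(triethylsilyloxy)oxolan-3-ylidene]-8-(triethylsilyloxy)deca-2,6-dien-1-yl acetate | CC(C)=C[C@H]1OC(=O)/C(=C\C[C@@H](O[Si](CC)(CC)CC)/C(C)=C/CC/C(C)=C/COC(C)=O)[C@@H]1O[Si](CC)(CC)CC
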